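The readings were computed on assumed constants, and the scatter is random.

- Amounts first: you wanted a quick figure for what Sunday's, Tuesday's and Wednesday's flasks hold at their end, and your hunch was that substrate sits on average 4.00 h during the feed, so the loss over the feed gives its rate at once.

| setting | north-east | Sunday's | Tuesday's | Wednesday's |
|---|---|---|---|---|
| substrate | 0.80 M (fed, over 8.0 h) | 0.40 M (fed, over 8.0 h) | 0.40 M (fed, over 8.0 h) | 0.40 M (fed, over 8.0 h) |
| second nucleophile | 0.70 equiv | 0.700 equiv | 0.700 equiv | 0.700 equiv |
| solid first nucleophile | 0.80 equiv | 0.800 equiv | 0.800 equiv | 0.800 equiv |
| remark | run made earlier |  |  |  |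
| time |  | 25 h | 75 h | 220 h |

north-east run (percent of the substrate charged)

| time / h | target / % | substrate / % | other capture product / % | solvolysis product / % | side product / % |
|---|---|---|---|---|---|
| 1.33 | 0 | 15.4 | 1.0 | 0.1 | 0 |
| 2.50 | 0.4 | 29.9 | 0.5 | 2.5 | 0 |
| 4.00 | 0 | 46.1 | 3.0 | 3.3 | 1.1 |
| 5.00 | 1.6 | 55.5 | 1.1 | 6.1 | 0.8 |
| 6.00 | 0 | 66.7 | 0 | 10.1 | 1.1 |
| 8.00 | 0 | 84.0 | 0.7 | 13.1 | 0 |

(standard deviation of a reading: 1 percentage point)

- in percentages every species weighs as the substrate in it: one side product counts as two
- at the start none of the solid first nucleophile is in solution
- a reading or a percentage of target counts all its forms, free or not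
- percentages count the whole charge, also what has not yet gone in

- which of these there is most of at the end, counted by the substrate in it, Sunday's (target / other capture product / substrate / side product / solvolysis product)
- which of these there is most of at the end, counted by the substrate in it, Tuesday's (target / other capture product / substrate / side product / solvolysis product)
- which of these there is most of at the end, counted by the substrate in it, Wednesday's (target / other capture product / substrate / side product / solvolysis product)
- the largest of these amounts at the end, in percent of the substrate charged, Sunday's
- the largest of these amounts at the end, in percent of the substrate charged, Tuesday's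
- the largest of these amounts at the end, in percent of the substrate charged, Wednesday's

- I took your hunch as my first round: the north-east run's reading was 84.0 % of its charge as substrate at 8.00 h, so twice the lost fraction gave 0.320 for rate times feed time.
- But substrate already gone can't go again, so the lost fraction is close to half that product, times one minus a third of it; I put each answer back in and got 0.358, then 0.363.
- That gave 0.0454 h⁻¹ for the loss constant, the fraction of the substrate present that goes per hour.
- I assumed first order, so the new flasks should match the north-east fraction at the end of the feed and decay from there, leaving 38.8 % on Sunday's, 4.00 % on Tuesday's and 0.00552 % on Wednesday's.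
- The north-east readings, summed, put 15.2 % of what other capture product and solvolysis product held together in other capture product; scaling by 0.40 M over 0.80 M gave my estimate of 7.59 %, a rough figure given the scatter.
- I set target and side product at nil, so my solvolysis product came to 56.5 %, 88.7 % and 92.4 %, already ahead of Sunday's substrate.
- The forecast named solvolysis product, solvolysis product and solvolysis product at 50 %, 82 % and 84 %, each lower than mine: “Solvolysis product dominates throughout”.
- The flasks gave solvolysis product, solvolysis product and solvolysis product at 57.7 %, 89.8 % and 93.3 %, with substrate at 38.2 % on Sunday's and 3.81 % on Tuesday's.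

    substrate → intermediate (k = 0.0460 h⁻¹)
    first nucleophile + intermediate → target (k = 260 M⁻¹ h⁻¹)
    second nucleophile + intermediate → other capture product (k = 320 M⁻¹ h⁻¹)
    intermediate → solvolysis product (k = 1300 h⁻¹)
    substrate + target → side product (k = 0.170 M⁻¹ h⁻¹)
    solid first nucleophile ⇌ first nucleophile, rate k6*(cs6 - [first nucleophile]) while solid is left; crystals form when [first nucleophile] > cs6 (solubility = 0.0640 M, k = 0.0170 h⁻¹)
    first nucleophile + target ⇌ idle adduct, settled at all times (K = 0.670 M⁻¹)

- My loss constant means a half-life of 15.3 h, and Sunday's flask shows 15 h at 25.0 h for the passing of substrate into intermediate, while at 12.1 h its intermediate went into solvolysis product at 15 times the rate of its passing into other capture product. The same constant, applied to Sunday's recipe read at 15 h, leaves 61.1 % of the charge as substrate, and that neighbour flask holds 60.6 %.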